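**Strategy.** Ring atoms are labelled C1 (tertiary carbinol) to C6, with Br and CH3 on C4 and Cl on C5; the side chain runs C7–C11. C1 and C5 sit 1,3 to each other with only C6 between them, so linking them for a time recasts the cyclohexane as a bicyclo[3.1.0]hexane. One enantioselective copper-carbene addition of a terminal diazoketone onto its own 1,1-disubstituted alkene makes C5–C1 and C5–C6, closes the cyclopentanone and the cyclopropane and sets both ring-fusion stereocentres. Methyl addition at C4 and acid-mediated C1–C5 scission, water attacking C1 from the rear, later unveil the 4-methylcyclohex-3-enol. The precursor is an acyclic α-diazoketone carrying a 2-(silyloxymethyl)allyl terminus.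

Key step: step 5

Assumption: the facial sense of the copper catalyst on this substrate cannot be predicted with certainty; the (S,S)-ligand is written, and its equally available (R,R)-antipode is to be used should the (1R,5R)-ketone predominate.

Remark on the design: the oxygen on C7 is protected as its tert-butyldiphenylsilyl (TBDPS) ether. This group has to survive the aqueous acid of step 7, and its bulk keeps the primary oxygen out of steps 5, 8 and 9. With the C1 hydroxyl drawn "up", the target has Br (C4) up and Cl (C5) down. Inversion at C1 in step 7 therefore requires the (1S,5S)-ketone.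

Step 1
Reactants: 1 2-methylenepropane-1,3-diol
Product: 2 2-{[(tert-butyldiphenylsilyl)oxy]methyl}prop-2-en-1-ol
Conditions: NaH (1.0 equiv), THF, 0 °C to rt; t-BuPh2SiCl (1.0 equiv), rt
Reagents that add atoms: tert-butyl(chloro)diphenylsilane, CC(C)(C)[Si](Cl)(c1ccccc1)c1ccccc1
Why: O-silylation of the sparingly soluble monosodium alkoxide of a symmetrical diol should stop at the mono-ether, and the bulky silyl chloride further disfavours a second silylation.

Step 2
Reactants: 2 2-{[(tert-butyldiphenylsilyl)oxy]methyl}prop-2-en-1-ol; 3 triethyl orthoacetate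
Product: 4 ethyl 4-{[(tert-butyldiphenylsilyl)oxy]methyl}pent-4-enoate
Conditions: MeC(OEt)3 (6 equiv), EtCO2H (0.1 equiv), 140 °C, EtOH distilled off
Reagents that add atoms: none
Why: Johnson–Claisen rearrangement: acid-catalysed exchange gives the mixed ketene acetal of the allylic alcohol, whose [3,3]-sigmatropic shift forms the C2–C3 bond and regenerates the 1,1-disubstituted alkene (C1=C6) carrying the silyloxymethyl group.

Step 3
Reactants: 4 ethyl 4-{[(tert-butyldiphenylsilyl)oxy]methyl}pent-4-enoate
Product: 5 4-{[(tert-butyldiphenylsilyl)oxy]methyl}pent-4-enoic acid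
Conditions: LiOH·H2O (3 equiv), THF/MeOH/H2O, rt; 1 M HCl to pH 3, 0 °C
Reagents that add atoms: lithium hydroxide, [Li+].[OH-]
Why: Saponification of the ethyl ester should leave the base-stable silyl ether and the alkene untouched, and brief cold acidification frees the acid.

Step 4
Reactants: 5 4-{[(tert-butyldiphenylsilyl)oxy]methyl}pent-4-enoic acid; 6 (trimethylsilyl)diazomethane
Product: 9 1-diazo-5-{[(tert-butyldiphenylsilyl)oxy]methyl}hex-5-en-2-one, via mixed carbonic anhydride 7 (not isolated), via C-silyl diazoketone 8 (not isolated)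
Conditions: i-BuOCOCl (1.1 equiv), Et3N (1.1 equiv), THF, −15 °C; Me3SiCHN2 (2 equiv, hexanes), MeCN, 0 °C to rt; aq. NaHCO3
Reagents that add atoms: none
Why: Acylation of the diazoalkane by the mixed anhydride (Arndt–Eistert-type diazoketone synthesis) gives the C-silyl diazoketone, which loses silicon on aqueous work-up; the mixed anhydride avoids the HCl of an acid chloride route, which could harm the allylic silyl ether.

Step 5
Reactants: 9 1-diazo-5-{[(tert-butyldiphenylsilyl)oxy]methyl}hex-5-en-2-one
Product: 10 (1S,5S)-5-{[(tert-butyldiphenylsilyl)oxy]methyl}bicyclo[3.1.0]hexan-2-one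
Conditions: (CuOTf)2·C6H6 (2.5 mol%), 2,2'-(propane-2,2-diyl)bis[(4S)-4-tert-butyl-4,5-dihydro-1,3-oxazole] (6 mol%), CH2Cl2, rt, 9 added over 10 h by syringe pump
Reagents that add atoms: none
Why: Loss of N2 from 9 at the monovalent copper–bis(oxazoline) centre gives an electrophilic copper carbene that adds to the tethered alkene in a concerted but asynchronous [2+1] event; the closest known reaction type is the copper bis(oxazoline)- or semicorrin-catalysed intramolecular cyclopropanation of alkenyl diazoketones to bicyclo[3.1.0]hexan-2-ones. The cyclopentanone closes through the bond from the carbene carbon (C5) to the internal alkene carbon (C1) in a 5-exo sense, and the cyclopropane closes through the bond from C5 to the terminal alkene carbon (C6); the two-carbon tether allows only the cis-fused bicycle. Both stereocentres (C1 and C5) arise together: their relative configuration is dictated by the cis fusion, and their absolute configuration by the C2-symmetric ligand on copper, which selects the alkene face that meets the carbene. The step needs enantioface selection and chemoselectivity for cyclopropanation over oxonium-ylide formation, C–H insertion and carbene dimerisation. The second is secured by the nucleophilic 1,1-disubstituted alkene, the bulky and weakly basic silyl ether oxygen, copper in place of rhodium and slow addition at high dilution.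

Step 6
Reactants: 10 (1S,5S)-5-{[(tert-butyldiphenylsilyl)oxy]methyl}bicyclo[3.1.0]hexan-2-one
Product: 11 (1S,2R,5S)-5-{[(tert-butyldiphenylsilyl)oxy]methyl}-2-methylbicyclo[3.1.0]hexan-2-ol (hydroxyl cis to the cyclopropane CH2; major epimer expected)
Conditions: MeLi (1.3 equiv), Et2O, −78 °C; H2O
Reagents that add atoms: methyllithium, [Li]C
Why: 1,2-Addition of methyllithium to the C4 carbonyl should occur mainly from the face away from the cyclopropane methylene; the configuration of this carbinol is immaterial because C4 becomes trigonal in step 7 and both epimers converge.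

Step 7
Reactants: 11 (1S,2R,5S)-5-{[(tert-butyldiphenylsilyl)oxy]methyl}-2-methylbicyclo[3.1.0]hexan-2-ol
Product: 12 (S)-1-{[(tert-butyldiphenylsilyl)oxy]methyl}-4-methylcyclohex-3-en-1-ol
Conditions: HClO4 (0.05 M), acetone/H2O (4:1), 0 °C to rt, stopped at full conversion; NaHCO3
Reagents that add atoms: water, O
Why: Cyclopropylcarbinyl–homoallyl rearrangement, the reaction type by which sabinene hydrate gives terpinen-4-ol: ionisation of the tertiary carbinol places positive charge at C4, the internal C1–C5 bond breaks to form the C4=C5 alkene and the six-membered ring, and water bonds to C1 on the side opposite the departing C5, so the C1 configuration of 10 is transferred with inversion; the inductively withdrawing CH2OSi group should disfavour a free C1 cation.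

Step 8
Reactants: 12 (S)-1-{[(tert-butyldiphenylsilyl)oxy]methyl}-4-methylcyclohex-3-en-1-ol
Product: 13 (1S,3S,6R)-3-{[(tert-butyldiphenylsilyl)oxy]methyl}-6-methyl-7-oxabicyclo[4.1.0]heptan-3-ol (epoxide oxygen cis to the hydroxyl)
Conditions: VO(acac)2 (2 mol%), t-BuOOH (1.5 equiv, decane), CH2Cl2, 0 °C to rt
Reagents that add atoms: tert-butyl hydroperoxide, CC(C)(C)OO
Why: Hydroxyl-directed epoxidation: the vanadium alkoxide of the homoallylic tertiary alcohol delivers peroxide oxygen to the alkene face it occupies (as with terpinen-4-ol), so the C4–C5 epoxide should form cis to the C1 hydroxyl, while the silylated primary oxygen cannot compete as a directing group.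

Step 9
Reactants: 13 (1S,3S,6R)-3-{[(tert-butyldiphenylsilyl)oxy]methyl}-6-methyl-7-oxabicyclo[4.1.0]heptan-3-ol
Product: 14 (1R,2R,4S)-4-{[(tert-butyldiphenylsilyl)oxy]methyl}-2-chloro-1-methylcyclohexane-1,4-diol
Conditions: Li2CuCl4 (1.5 equiv), THF, 0 °C to rt; pH 7 phosphate buffer
Reagents that add atoms: dilithium tetrachlorocuprate, [Li+].[Li+].[Cu+2].[Cl-].[Cl-].[Cl-].[Cl-]
Why: SN2-type, trans-diaxial epoxide opening by a nucleophilic chlorocuprate should put chloride on the less substituted C5 from the face opposite the epoxide oxygen (inversion), giving C5–Cl trans and C4–OH cis to the C1 hydroxyl; an aprotic, weakly Lewis-acidic chloride source is chosen so that C4 does not ionise and the C1 hydroxyl does not attack it transannularly.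

Step 10
Reactants: 14 (1R,2R,4S)-4-{[(tert-butyldiphenylsilyl)oxy]methyl}-2-chloro-1-methylcyclohexane-1,4-diol
Product: 15 (1R,2R,4S)-2-chloro-4-(hydroxymethyl)-1-methylcyclohexane-1,4-diol
Conditions: HF·pyridine, pyridine, THF, 0 °C to rt
Reagents that add atoms: none
Why: Fluoride cleavage of the primary silyl ether under buffered, non-basic conditions should free the C7 hydroxyl without the alkoxide formation that would close the trans-chlorohydrin back to the epoxide.

Step 11
Reactants: 15 (1R,2R,4S)-2-chloro-4-(hydroxymethyl)-1-methylcyclohexane-1,4-diol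
Product: 16 (1S,3R,4R)-3-chloro-1,4-dihydroxy-4-methylcyclohexane-1-carboxylic acid
Conditions: TEMPO (10 mol%), NaClO2 (2 equiv), NaOCl (5 mol%), MeCN/phosphate buffer (pH 6.7), 35 °C
Reagents that add atoms: sodium chlorite, [Na+].[O-]Cl=O
Why: Oxoammonium-catalysed oxidation with chlorite as terminal oxidant takes the only primary alcohol through the aldehyde to the acid at near-neutral pH; the tertiary alcohols and the secondary chloride are inert and no stereocentre is touched.

Step 12
Reactants: 16 (1S,3R,4R)-3-chloro-1,4-dihydroxy-4-methylcyclohexane-1-carboxylic acid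
Product: 17 S-ethyl (1S,3R,4R)-3-chloro-1,4-dihydroxy-4-methylcyclohexane-1-carbothioate
Conditions: EtSH (3 equiv), DCC (1.2 equiv), DMAP (10 mol%), CH2Cl2, 0 °C to rt
Reagents that add atoms: ethanethiol, CCS
Why: Carbodiimide-mediated (Steglich-type) thioesterification; the two tertiary hydroxyls are too hindered to be acylated, so only the thiol is expected to react.

Step 13
Reactants: 17 S-ethyl (1S,3R,4R)-3-chloro-1,4-dihydroxy-4-methylcyclohexane-1-carbothioate
Product: 18 S-ethyl (1S,3R,4R)-4-bromo-3-chloro-4-methyl-1-[(trimethylsilyl)oxy]cyclohexane-1-carbothioate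
Conditions: Me3SiBr (4 equiv), CH2Cl2, −20 °C to rt; Et3N (5 equiv), 0 °C
Reagents that add atoms: bromotrimethylsilane, C[Si](C)(C)Br
Why: SN1-type substitution of the tertiary C4 hydroxyl with neighbouring-group participation: the antiperiplanar C5 chlorine bridges the developing cation as a chloronium ion, so bromide should enter the tertiary C4 on the face the oxygen left (net retention, Br trans to Cl), whereas C1 cannot ionise next to the thioester carbonyl and its hydroxyl is merely silylated; any alkene from proton loss should re-add HBr in the same sense.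

Step 14
Reactants: 19 (R)-2-hydroxy-1,2,2-triphenylethyl acetate ((R)-HYTRA); 20 methacrolein
Product: 22 (1R)-2-hydroxy-1,2,2-triphenylethyl (3R)-3-hydroxy-4-methylpent-4-enoate, via dilithium enolate 21 (not isolated)
Conditions: LiN(i-Pr)2 (2.1 equiv), THF, −78 to 0 °C; MgBr2·OEt2 (2 equiv), −78 °C; 20, THF/2-methylbutane, −120 °C; aq. NH4Cl; recrystallisation
Reagents that add atoms: none
Why: Auxiliary-controlled acetate aldol addition: the chiral triphenylglycol ester enolate selects one face of the aldehyde and, by analogy with its additions to α-branched aldehydes, should give the (3R)-carbinol (C10), with recrystallisation expected to remove the minor diastereomer.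

Step 15
Reactants: 22 (1R)-2-hydroxy-1,2,2-triphenylethyl (3R)-3-hydroxy-4-methylpent-4-enoate
Product: 23 (1R)-2-hydroxy-1,2,2-triphenylethyl (3R)-4-methyl-3-[(triethylsilyl)oxy]pent-4-enoate
Conditions: Et3SiCl (1.2 equiv), imidazole (2 equiv), DMF, 0 °C to rt
Reagents that add atoms: chlorotriethylsilane, CC[Si](Cl)(CC)CC
Why: Imidazole-promoted silylation should occur only at the secondary allylic hydroxyl, the tertiary hydroxyl of the auxiliary being too hindered.

Step 16
Reactants: 23 (1R)-2-hydroxy-1,2,2-triphenylethyl (3R)-4-methyl-3-[(triethylsilyl)oxy]pent-4-enoate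
Product: 24 (3R)-4-methyl-3-[(triethylsilyl)oxy]pent-4-en-1-ol
Conditions: LiAlH4 (2 equiv), Et2O, 0 °C; H2O, aq. NaOH
Reagents that add atoms: none
Why: Hydride reduction of the ester releases the primary alcohol and the recoverable auxiliary diol; the silyl ether and the C10 centre are not involved.

Step 17
Reactants: 24 (3R)-4-methyl-3-[(triethylsilyl)oxy]pent-4-en-1-ol
Product: 25 triethyl{[(3R)-5-iodo-2-methylpent-1-en-3-yl]oxy}silane
Conditions: I2 (1.2 equiv), PPh3 (1.2 equiv), imidazole (1.5 equiv), CH2Cl2, 0 °C to rt, dark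
Reagents that add atoms: iodine, II
Why: Appel-type iodination: iodide displaces the primary oxyphosphonium group by SN2, remote from the stereocentre.

Step 18
Reactants: 18 S-ethyl (1S,3R,4R)-4-bromo-3-chloro-4-methyl-1-[(trimethylsilyl)oxy]cyclohexane-1-carbothioate; 25 triethyl{[(3R)-5-iodo-2-methylpent-1-en-3-yl]oxy}silane
Product: 27 (4R)-1-{(1S,3R,4R)-4-bromo-3-chloro-4-methyl-1-[(trimethylsilyl)oxy]cyclohexyl}-5-methyl-4-[(triethylsilyl)oxy]hex-5-en-1-one, via alkylzinc iodide 26 (not isolated)
Conditions: 25, Zn dust (activated with Me3SiCl and 1,2-dibromoethane), LiCl, THF, 30 °C, solution decanted from Zn; 18, PdCl2(PPh3)2 (10 mol%), toluene, rt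
Reagents that add atoms: none
Why: Fukuyama coupling: zinc inserts into the primary C–I bond, and zerovalent palladium formed in situ inserts into the thioester C–S bond, transmetalates and reductively eliminates to the ketone (C7–C8 bond) without over-addition; the weakly basic organozinc should tolerate the tertiary bromide and secondary chloride, and zinc metal is removed first so that the vicinal dihalide is not reduced.

Step 19
Reactants: 27 (4R)-1-{(1S,3R,4R)-4-bromo-3-chloro-4-methyl-1-[(trimethylsilyl)oxy]cyclohexyl}-5-methyl-4-[(triethylsilyl)oxy]hex-5-en-1-one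
Product: 28 {[(3R)-6-{(1S,3R,4R)-4-bromo-3-chloro-4-methyl-1-[(trimethylsilyl)oxy]cyclohexyl}-2-methylhepta-1,6-dien-3-yl]oxy}triethylsilane
Conditions: Ph3PCH3Br (3 equiv), KN(SiMe3)2 (2.8 equiv), THF, 0 °C; 27, 0 °C to rt
Reagents that add atoms: methyltriphenylphosphonium bromide, C[P+](c1ccccc1)(c1ccccc1)c1ccccc1.[Br-]
Why: Wittig methylenation of the C7 ketone; the silylated C1 oxygen prevents alkoxide formation and α-ketol rearrangement, and the low temperature with only a slight excess of ylide should limit base-induced loss of HBr.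

Step 20
Reactants: 28 {[(3R)-6-{(1S,3R,4R)-4-bromo-3-chloro-4-methyl-1-[(trimethylsilyl)oxy]cyclohexyl}-2-methylhepta-1,6-dien-3-yl]oxy}triethylsilane
Product: 29 (1S,3R,4R)-4-bromo-3-chloro-1-[(5R)-5-hydroxy-6-methylhepta-1,6-dien-2-yl]-4-methylcyclohexan-1-ol (CNP0197601.3)
Conditions: HF·pyridine, pyridine, THF, 0 °C
Reagents that add atoms: none
Why: Pyridine-buffered fluoride cleavage of both silyl ethers avoids basic fluoride (elimination of HBr) and strong acid (ionisation of the allylic tertiary alcohol) and should release the target with all four stereocentres intact.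

**Compound list**

1 | 2-methylenepropane-1,3-diol | C=C(CO)CO | starting material
2 | 2-{[(tert-butyldiphenylsilyl)oxy]methyl}prop-2-en-1-ol | C=C(CO)CO[Si](c1ccccc1)(c1ccccc1)C(C)(C)C | intermediate
3 | triethyl orthoacetate | CC(OCC)(OCC)OCC | starting material
4 | ethyl 4-{[(tert-butyldiphenylsilyl)oxy]methyl}pent-4-enoate | CCOC(=O)CCC(=C)CO[Si](c1ccccc1)(c1ccccc1)C(C)(C)C | intermediate
5 | 4-{[(tert-butyldiphenylsilyl)oxy]methyl}pent-4-enoic acid | OC(=O)CCC(=C)CO[Si](c1ccccc1)(c1ccccc1)C(C)(C)C | intermediate
6 | (trimethylsilyl)diazomethane | C[Si](C)(C)C=[N+]=[N-] | starting material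
7 | mixed anhydride of 5 with isobutyl hydrogen carbonate | CC(C)COC(=O)OC(=O)CCC(=C)CO[Si](c1ccccc1)(c1ccccc1)C(C)(C)C | intermediate
8 | 1-diazo-1-(trimethylsilyl)-5-{[(tert-butyldiphenylsilyl)oxy]methyl}hex-5-en-2-one | C[Si](C)(C)C(=[N+]=[N-])C(=O)CCC(=C)CO[Si](c1ccccc1)(c1ccccc1)C(C)(C)C | intermediate
9 | 1-diazo-5-{[(tert-butyldiphenylsilyl)oxy]methyl}hex-5-en-2-one | [N-]=[N+]=CC(=O)CCC(=C)CO[Si](c1ccccc1)(c1ccccc1)C(C)(C)C | intermediate
10 | (1S,5S)-5-{[(tert-butyldiphenylsilyl)oxy]methyl}bicyclo[3.1.0]hexan-2-one | O=C1CC[C@]2(CO[Si](c3ccccc3)(c3ccccc3)C(C)(C)C)C[C@H]12 | intermediate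
11 | (1S,2R,5S)-5-{[(tert-butyldiphenylsilyl)oxy]methyl}-2-methylbicyclo[3.1.0]hexan-2-ol | C[C@@]1(O)CC[C@]2(CO[Si](c3ccccc3)(c3ccccc3)C(C)(C)C)C[C@H]12 | intermediate
12 | (S)-1-{[(tert-butyldiphenylsilyl)oxy]methyl}-4-methylcyclohex-3-en-1-ol | CC(C)(C)[Si](c1ccccc1)(c1ccccc1)OC[C@]1(O)CCC(C)=CC1 | intermediate
13 | (1S,3S,6R)-3-{[(tert-butyldiphenylsilyl)oxy]methyl}-6-methyl-7-oxabicyclo[4.1.0]heptan-3-ol | CC(C)(C)[Si](c1ccccc1)(c1ccccc1)OC[C@]1(O)CC[C@@]2(C)O[C@H]2C1 | intermediate
14 | (1R,2R,4S)-4-{[(tert-butyldiphenylsilyl)oxy]methyl}-2-chloro-1-methylcyclohexane-1,4-diol | CC(C)(C)[Si](c1ccccc1)(c1ccccc1)OC[C@]1(O)CC[C@@](C)(O)[C@H](Cl)C1 | intermediate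
15 | (1R,2R,4S)-2-chloro-4-(hydroxymethyl)-1-methylcyclohexane-1,4-diol | OC[C@]1(O)CC[C@@](C)(O)[C@H](Cl)C1 | intermediate
16 | (1S,3R,4R)-3-chloro-1,4-dihydroxy-4-methylcyclohexane-1-carboxylic acid | OC(=O)[C@]1(O)CC[C@@](C)(O)[C@H](Cl)C1 | intermediate
17 | S-ethyl (1S,3R,4R)-3-chloro-1,4-dihydroxy-4-methylcyclohexane-1-carbothioate | CCSC(=O)[C@]1(O)CC[C@@](C)(O)[C@H](Cl)C1 | intermediate
18 | S-ethyl (1S,3R,4R)-4-bromo-3-chloro-4-methyl-1-[(trimethylsilyl)oxy]cyclohexane-1-carbothioate | CCSC(=O)[C@]1(O[Si](C)(C)C)CC[C@@](C)(Br)[C@H](Cl)C1 | intermediate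
19 | (R)-2-hydroxy-1,2,2-triphenylethyl acetate | CC(=O)O[C@H](c1ccccc1)C(O)(c1ccccc1)c1ccccc1 | starting material
20 | methacrolein | C=C(C)C=O | starting material
21 | dilithium enolate of 19 (lithium alkoxide and lithium ester enolate) | [Li]OC(=C)O[C@H](c1ccccc1)C(O[Li])(c1ccccc1)c1ccccc1 | intermediate
22 | (1R)-2-hydroxy-1,2,2-triphenylethyl (3R)-3-hydroxy-4-methylpent-4-enoate | C=C(C)[C@H](O)CC(=O)O[C@H](c1ccccc1)C(O)(c1ccccc1)c1ccccc1 | intermediate
23 | (1R)-2-hydroxy-1,2,2-triphenylethyl (3R)-4-methyl-3-[(triethylsilyl)oxy]pent-4-enoate | C=C(C)[C@H](O[Si](CC)(CC)CC)CC(=O)O[C@H](c1ccccc1)C(O)(c1ccccc1)c1ccccc1 | intermediate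
24 | (3R)-4-methyl-3-[(triethylsilyl)oxy]pent-4-en-1-ol | C=C(C)[C@H](O[Si](CC)(CC)CC)CCO | intermediate
25 | triethyl{[(3R)-5-iodo-2-methylpent-1-en-3-yl]oxy}silane | C=C(C)[C@H](O[Si](CC)(CC)CC)CCI | intermediate
26 | iodo{(3R)-4-methyl-3-[(triethylsilyl)oxy]pent-4-en-1-yl}zinc | C=C(C)[C@H](O[Si](CC)(CC)CC)CC[Zn]I | intermediate
27 | (4R)-1-{(1S,3R,4R)-4-bromo-3-chloro-4-methyl-1-[(trimethylsilyl)oxy]cyclohexyl}-5-methyl-4-[(triethylsilyl)oxy]hex-5-en-1-one | C=C(C)[C@H](O[Si](CC)(CC)CC)CCC(=O)[C@]1(O[Si](C)(C)C)CC[C@@](C)(Br)[C@H](Cl)C1 | intermediate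
28 | {[(3R)-6-{(1S,3R,4R)-4-bromo-3-chloro-4-methyl-1-[(trimethylsilyl)oxy]cyclohexyl}-2-methylhepta-1,6-dien-3-yl]oxy}triethylsilane | C=C(C)[C@H](O[Si](CC)(CC)CC)CCC(=C)[C@]1(O[Si](C)(C)C)CC[C@@](C)(Br)[C@H](Cl)C1 | intermediate
29 | (1S,3R,4R)-4-bromo-3-chloro-1-[(5R)-5-hydroxy-6-methylhepta-1,6-dien-2-yl]-4-methylcyclohexan-1-ol | C=C(C)[C@H](O)CCC(=C)[C@]1(O)CC[C@@](C)(Br)[C@H](Cl)C1 | target

**Step count.** Total: 20 steps. Longest linear sequence: 16 steps (steps 1–13, then 18–20); the side chain takes 4 steps (14–17).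

**Steps most likely to fail**

Step 5. The catalyst may not discriminate the two faces of the 1,1-disubstituted alkene well enough, and the carbene may dimerise instead of cyclising. Fallback: setting out from diazoketone 9, the cyclisation is run with achiral Cu(acac)2 in warm CH2Cl2 to give the racemic cis-fused ketone F1. Lithiated (S)-N,S-dimethyl-S-phenylsulfoximine (n-BuLi, THF, −78 °C) is then added to the carbonyl group and the diastereomeric adducts are separated by chromatography. The adduct derived from the (1S,5S)-ketone, the β-hydroxy sulfoximine F2, is heated in toluene, which reverses the addition and returns enantiopure ketone 10. Enantiocontrol by catalyst is thus replaced by a resolution.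

Step 7. The ionisation may become stepwise, eroding the stereochemical fidelity at C1. Alternatively the cation may be diverted to proton loss or to cleavage of the external cyclopropane bond, because the oxygen on C7 makes C1 a poorer cationic terminus. Fallback: setting out from carbinol 11, Bu4NF removes the silyl group to give the cyclopropyl diol F3, and benzoyl chloride in pyridine acylates only the primary hydroxyl to give the benzoate F4. The same aqueous acid is then applied. The benzoate carbonyl oxygen should now capture C1 from the face opposite C5 through a five-membered 1,3-dioxolan-2-ylium ion. This internal nucleophile directs cleavage to the C1–C5 bond and fixes the C1–O bond before water hydrolyses the ion to the hydroxy benzoate F5. Methanolysis (K2CO3, MeOH) gives the diol F6, and selective silylation of the primary hydroxyl (t-BuPh2SiCl, imidazole) returns to cyclohexenol 12.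

Step 9. Chloride may attack the tertiary C4 instead of C5, since the conformer with the C1 oxygen axial favours trans-diaxial opening there. The C1 hydroxyl may also capture C4 across the ring once the C4–O bond loosens. Fallback: setting out from cyclohexenol 12, the chlorine is introduced by chlorocycloetherification with trichloroisocyanuric acid (CH2Cl2, 0 °C). The C1 hydroxyl adds to C4 (Markovnikov, 5-exo) anti to the chloronium ion, which can only be opened from the face opposite the hydroxyl. This should give the bridged chloro ether F7 with chlorine on C5 trans to the C1 oxygen. Bu4NF then gives the primary alcohol F8, TEMPO/NaOCl/NaClO2 gives the acid F9, and EtSH/DCC/DMAP gives the thioester F10. Finally Me3SiBr cleaves the strained ether at C4, assisted by the C5 chlorine, with bromide entering on the face the oxygen leaves and silicon staying on the C1 oxygen. This rejoins the route at 18 and bypasses epoxide 13 and chlorohydrin 14.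

**Further compounds**

F1 | step 5 | racemic cis-5-{[(tert-butyldiphenylsilyl)oxy]methyl}bicyclo[3.1.0]hexan-2-one | O=C1CCC2(CO[Si](c3ccccc3)(c3ccccc3)C(C)(C)C)CC12
F2 | step 5 | (1S,2R,5S)-5-{[(tert-butyldiphenylsilyl)oxy]methyl}-2-{[(S)-N-methyl-S-phenylsulfonimidoyl]methyl}bicyclo[3.1.0]hexan-2-ol | CN=[S@@](C[C@@]1(O)CC[C@]2(CO[Si](c3ccccc3)(c3ccccc3)C(C)(C)C)C[C@H]12)(=O)c1ccccc1
F3 | step 7 | (1S,2R,5S)-5-(hydroxymethyl)-2-methylbicyclo[3.1.0]hexan-2-ol | C[C@@]1(O)CC[C@]2(CO)C[C@H]12
F4 | step 7 | primary benzoate of F3, [(1S,4R,5S)-4-hydroxy-4-methylbicyclo[3.1.0]hexan-1-yl]methyl benzoate | C[C@@]1(O)CC[C@]2(COC(=O)c3ccccc3)C[C@H]12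
F5 | step 7 | [(1S)-1-hydroxy-4-methylcyclohex-3-en-1-yl]methyl benzoate | O=C(OC[C@]1(O)CCC(C)=CC1)c1ccccc1
F6 | step 7 | (1S)-1-(hydroxymethyl)-4-methylcyclohex-3-en-1-ol | OC[C@]1(O)CCC(C)=CC1
F7 | step 9 | (1R,2R,4S)-4-{[(tert-butyldiphenylsilyl)oxy]methyl}-2-chloro-1-methyl-7-oxabicyclo[2.2.1]heptane (chlorine endo) | CC(C)(C)[Si](c1ccccc1)(c1ccccc1)OC[C@@]12CC[C@@](C)(O1)[C@H](Cl)C2
F8 | step 9 | [(1S,3R,4R)-3-chloro-4-methyl-7-oxabicyclo[2.2.1]heptan-1-yl]methanol | OC[C@@]12CC[C@@](C)(O1)[C@H](Cl)C2
F9 | step 9 | (1S,3R,4R)-3-chloro-4-methyl-7-oxabicyclo[2.2.1]heptane-1-carboxylic acid | OC(=O)[C@@]12CC[C@@](C)(O1)[C@H](Cl)C2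
F10 | step 9 | S-ethyl (1S,3R,4R)-3-chloro-4-methyl-7-oxabicyclo[2.2.1]heptane-1-carbothioate | CCSC(=O)[C@@]12CC[C@@](C)(O1)[C@H](Cl)C2
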